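**Plan**

- Retrosynthesis: the two lactone bonds C15–C16 and O–C2 are cut together, which takes CO2 out of the α-methylene-γ-lactone. Then C1–C2 of the 14-membered ring is cut, then C13–C14. The C2–C13 chain with its three E olefins is (2E,6E)-farnesol.
- Forward: the farnesyl chain is oxidised at C13, then a C13–C14 aldol adds a C4 ynone. The 14-membered carbocycle is closed at C1–C2 by intramolecular allenylindium addition. The lactone ring is made last by CO2 annulation, and O-silyl is exchanged for O-acetyl.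
- Feature used: in the 14-membered ring, C2 is allylic to the C3=C4(Me) olefin, so an η3-allyl palladium unit C2–C3–C4 can be generated at the lactone O-carbon. C2 is also 1,3-related through C1 to the exocyclic 1,1-disubstituted vinyl carbon C15, which can carry boron. CO2 spans C15 and C2 and closes the five-membered ring O–C16–C15–C1–C2.
- Stereochemistry: C13 comes from a catalytic asymmetric Mukaiyama aldol. The propargylic carbinol comes from Noyori transfer hydrogenation and is relayed to C1 and C2 in one event (anti SN2′ then syn SE2′, anti adduct). C2 is then inverted by Mitsunobu esterification and retained by double inversion in the key step.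

Key step: step 13

Numbering used below (cembrane): C1 = ring CH carrying C15; C15 = α-carbon; C16 = lactone C=O; C17 = exocyclic CH2; C2 = O–CH; C13 = CH–OAc; C14 = CH2.

Assumption: in step 4 the (R,R)-bisphosphoramide is taken to direct addition to the Re face of the aldehyde (12R in 8); if the sense is opposite, the (S,S)-catalyst is used and nothing else changes.

**Route**

Step 1
Reactants: 1 (2E,6E)-farnesol
Product: 2 (2E,6E)-farnesyl acetate
Conditions: Ac2O, pyridine, DMAP (cat.), CH2Cl2, 0 °C → rt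
Reagents that add atoms: acetic anhydride, CC(=O)OC(C)=O
Why: O-acylation protects the primary allylic alcohol as an ester that should survive the oxidation, Lewis-acid aldol, silylation and transfer hydrogenation and is later removed together with the alkynyl silane.

Step 2
Reactants: 2 (2E,6E)-farnesyl acetate
Product: 4 (2E,6E,10E)-3,7,11-trimethyl-12-oxododeca-2,6,10-trien-1-yl acetate, via allylic alcohol 3 (not isolated)
Conditions: SeO2 (0.3 equiv), t-BuOOH, salicylic acid (cat.), CH2Cl2, rt; then MnO2 (excess), CH2Cl2, rt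
Reagents that add atoms: tert-butyl hydroperoxide, CC(C)(C)OO
Why: Sharpless SeO2/TBHP allylic oxidation (ene reaction then [2,3]-shift) should attack the distal, most electron-rich trisubstituted olefin at its trans-methyl group to give the (E)-allylic alcohol 3, which MnO2 oxidises selectively to the (E)-enal.

Step 3
Reactants: 5 4-(trimethylsilyl)but-3-yn-2-one
Product: 6 trimethyl{[4-(trimethylsilyl)but-1-en-3-yn-2-yl]oxy}silane
Conditions: TMSOTf, Et3N, Et2O, 0 °C
Reagents that add atoms: trimethylsilyl triflate, C[Si](C)(C)OS(=O)(=O)C(F)(F)F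
Why: soft enolisation and O-silylation of the methyl ketone (the only enolisable position) gives the enol silane needed for a Mukaiyama aldol.

Step 4
Reactants: 4 (2E,6E,10E)-3,7,11-trimethyl-12-oxododeca-2,6,10-trien-1-yl acetate; 6 trimethyl{[4-(trimethylsilyl)but-1-en-3-yn-2-yl]oxy}silane
Product: 8 (2E,6E,10E,12R)-12-hydroxy-3,7,11-trimethyl-14-oxo-16-(trimethylsilyl)hexadeca-2,6,10-trien-15-yn-1-yl acetate, via trichlorosilyl aldolate 7 (not isolated)
Conditions: SiCl4 (1.5 equiv), (R,R)-BINAM-derived bisphosphoramide (Denmark, 5 mol %), i-Pr2NEt (10 mol %), CH2Cl2, −78 °C; aq. KF/NaHCO3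
Reagents that add atoms: none
Why: Lewis-base-activated SiCl4 binds the conjugated aldehyde and the enol silane adds 1,2 through an open transition state (catalytic asymmetric Mukaiyama aldol, a type established for enals with methyl-ketone enol silanes), so the carbinol centre (chain C12 = ring C13, R) is set by the catalyst.

Step 5
Reactants: 8 (2E,6E,10E,12R)-12-hydroxy-3,7,11-trimethyl-14-oxo-16-(trimethylsilyl)hexadeca-2,6,10-trien-15-yn-1-yl acetate
Product: 9 (2E,6E,10E,12R)-12-[(tert-butyldimethylsilyl)oxy]-3,7,11-trimethyl-14-oxo-16-(trimethylsilyl)hexadeca-2,6,10-trien-15-yn-1-yl acetate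
Conditions: TBSOTf, 2,6-lutidine, CH2Cl2, −78 °C
Reagents that add atoms: tert-butyldimethylsilyl triflate, CC(C)(C)[Si](C)(C)OS(=O)(=O)C(F)(F)F
Why: low-temperature O-silylation caps the β-hydroxy ynone before it can cyclise or eliminate and gives a group that is not an allylic leaving group in the later palladium step.

Step 6
Reactants: 9 (2E,6E,10E,12R)-12-[(tert-butyldimethylsilyl)oxy]-3,7,11-trimethyl-14-oxo-16-(trimethylsilyl)hexadeca-2,6,10-trien-15-yn-1-yl acetate
Product: 10 (2E,6E,10E,12R,14R)-12-[(tert-butyldimethylsilyl)oxy]-14-hydroxy-3,7,11-trimethyl-16-(trimethylsilyl)hexadeca-2,6,10-trien-15-yn-1-yl acetate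
Conditions: Ru[(R,R)-TsDPEN](p-cymene) (2 mol %, base-free amido complex), i-PrOH, rt
Reagents that add atoms: none
Why: Noyori asymmetric transfer hydrogenation of the ynone, with the alkynyl group in the CH/π-stabilised position, should give the 14R propargylic alcohol by catalyst control regardless of the remote C12 centre; base-free conditions avoid β-elimination of the silyloxy group.

Step 7
Reactants: 10 (2E,6E,10E,12R,14R)-12-[(tert-butyldimethylsilyl)oxy]-14-hydroxy-3,7,11-trimethyl-16-(trimethylsilyl)hexadeca-2,6,10-trien-15-yn-1-yl acetate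
Product: 11 (2E,6E,10E,12R,14R)-12-[(tert-butyldimethylsilyl)oxy]-3,7,11-trimethylhexadeca-2,6,10-trien-15-yne-1,14-diol
Conditions: K2CO3 (cat.), MeOH, 0 °C
Reagents that add atoms: none
Why: methanolysis removes the primary acetate and the alkynyl C–SiMe3 group in one operation while the secondary TBS ether stays (short reaction time limits 1,3-silyl migration).

Step 8
Reactants: 11 (2E,6E,10E,12R,14R)-12-[(tert-butyldimethylsilyl)oxy]-3,7,11-trimethylhexadeca-2,6,10-trien-15-yne-1,14-diol
Product: 12 (2E,6E,10E,12R,14R)-12-[(tert-butyldimethylsilyl)oxy]-14-hydroxy-3,7,11-trimethylhexadeca-2,6,10-trien-15-ynal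
Conditions: TEMPO (10 mol %), PhI(OAc)2 (1.1 equiv), CH2Cl2, rt
Reagents that add atoms: none
Why: oxoammonium (TEMPO/BAIB) oxidation is selective for the primary allylic alcohol over the hindered secondary propargylic alcohol and should give the (E)-enal without over-oxidation.

Step 9
Reactants: 12 (2E,6E,10E,12R,14R)-12-[(tert-butyldimethylsilyl)oxy]-14-hydroxy-3,7,11-trimethylhexadeca-2,6,10-trien-15-ynal
Product: 13 (2E,6E,10E,12R,14R)-12-[(tert-butyldimethylsilyl)oxy]-3,7,11-trimethyl-1-oxohexadeca-2,6,10-trien-15-yn-14-yl methanesulfonate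
Conditions: MsCl, Et3N, CH2Cl2, −40 → −20 °C; used crude
Reagents that add atoms: methanesulfonyl chloride, CS(=O)(=O)Cl
Why: O-sulfonylation with retention turns the propargylic alcohol into the leaving group for SN2′ oxidative addition; the enal and silyl ether are inert.

Step 10
Reactants: 13 (2E,6E,10E,12R,14R)-12-[(tert-butyldimethylsilyl)oxy]-3,7,11-trimethyl-1-oxohexadeca-2,6,10-trien-15-yn-14-yl methanesulfonate
Product: 15 (1S,2R,3E,7E,11E,13R)-13-[(tert-butyldimethylsilyl)oxy]-1-ethynyl-4,8,12-trimethylcyclotetradeca-3,7,11-trien-2-ol, via allenylindium species 14 (not isolated)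
Conditions: Pd(dppf)Cl2 (5 mol %), InI (1.5 equiv), THF–HMPA 3:1, rt, slow addition of 13 (final ca. 3 mM)
Reagents that add atoms: none
Why: Marshall-type propargylic umpolung: Pd(0) displaces the mesylate anti (SN2′), InI transmetallates to the (P)-allenylindium 14, and this adds to the enal through a cyclic SE2′ transition state, so C1–C2 forms with net inversion at the former carbinol carbon (C1 = S) and the anti preference sets C2 (R); high dilution favours the 14-membered ring.

Step 11
Reactants: 15 (1S,2R,3E,7E,11E,13R)-13-[(tert-butyldimethylsilyl)oxy]-1-ethynyl-4,8,12-trimethylcyclotetradeca-3,7,11-trien-2-ol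
Product: 17 (1S,2S,3E,7E,11E,13R)-13-[(tert-butyldimethylsilyl)oxy]-4,8,12-trimethyl-1-[1-(4,4,5,5-tetramethyl-1,3,2-dioxaborolan-2-yl)ethenyl]cyclotetradeca-3,7,11-trien-2-ol, via alkenylalane 16 (not isolated)
Conditions: Ni(dppp)Cl2 (3 mol %), DIBAL-H (2.5 equiv), THF, 0 °C → rt; then MeOBpin (3 equiv), 0 °C → rt; Rochelle salt
Reagents that add atoms: 2-methoxy-4,4,5,5-tetramethyl-1,3,2-dioxaborolane, COB1OC(C)(C)C(C)(C)O1
Why: Ni(dppp)-catalysed hydroalumination of a terminal alkyne places aluminium on the internal carbon (α-selective), and the alkenylalane is trapped by the borate with retention while the alcohol is carried as its aluminium alkoxide; no stereocentre is touched (the C2 descriptor changes from R to S only because boron lowers the CIP rank of C1).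

Step 12
Reactants: 17 (1S,2S,3E,7E,11E,13R)-13-[(tert-butyldimethylsilyl)oxy]-4,8,12-trimethyl-1-[1-(4,4,5,5-tetramethyl-1,3,2-dioxaborolan-2-yl)ethenyl]cyclotetradeca-3,7,11-trien-2-ol
Product: 18 (1S,2R,3E,7E,11E,13R)-13-[(tert-butyldimethylsilyl)oxy]-4,8,12-trimethyl-1-[1-(4,4,5,5-tetramethyl-1,3,2-dioxaborolan-2-yl)ethenyl]cyclotetradeca-3,7,11-trien-2-yl 4-nitrobenzoate
Conditions: 4-nitrobenzoic acid, PPh3, DIAD, THF, 0 °C → rt
Reagents that add atoms: 4-nitrobenzoic acid, O=C(O)c1ccc(cc1)[N+](=O)[O-]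
Why: Mitsunobu esterification displaces the alkoxyphosphonium with inversion at C2, which brings C2 to the geometry of the target and installs the allylic leaving group at the same time; the boronate is inert.

Step 13
Reactants: 18 (1S,2R,3E,7E,11E,13R)-13-[(tert-butyldimethylsilyl)oxy]-4,8,12-trimethyl-1-[1-(4,4,5,5-tetramethyl-1,3,2-dioxaborolan-2-yl)ethenyl]cyclotetradeca-3,7,11-trien-2-yl 4-nitrobenzoate; 19 carbon dioxide
Product: 21 (1S,2S,3E,7E,11E,13R)-13-[(tert-butyldimethylsilyl)oxy]cembra-3,7,11,15(17)-tetraen-16,2-olide, via caesium acrylate 20 (not isolated)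
Conditions: [(IPr)CuCl] (5 mol %), CsF (3 equiv), CO2 (1 atm), 1,4-dioxane, 80 °C; then Pd(PPh3)4 (5 mol %), 25 → 40 °C, same flask
Reagents that add atoms: carbon dioxide (19), O=C=O
Why: Proposed new method: B→Cu transmetallation of the 1,1-disubstituted alkenylboronate gives an NHC–copper alkenyl that inserts CO2 at C15 (C15–C16 bond) to give caesium acrylate 20, then Pd(0) ionises the allylic 4-nitrobenzoate at C2 with inversion to an η3-allyl complex over C2–C3–C4 and the tethered carboxylate attacks C2 anti to palladium (O–C2 bond); the closest known reaction types are the copper-catalysed carboxylation of alkenylboronic esters with CO2 and the Pd-catalysed allylic substitution by carboxylates (Tsuji–Trost lactonisation), merged here into a formal [3+2] annulation of CO2. The only ring closed is the γ-lactone, by 5-exo attack of oxygen on the proximal allyl terminus C2 (a 5-membered ring rather than a 7-membered ring through C4). The new stereocentre C2 is controlled by the double inversion, i.e. net retention of the configuration set in step 12, which places the lactone oxygen cis to the C1–C15 bond; C1 and C13 are untouched, and the 3E geometry should be kept because C5 remains syn on the allyl unit. The step needs CO2 insertion to outrun acyl transfer or SN2′ coupling of the alkenylcopper, which the CO2 excess, the carboxylate ester (a poor leaving group for copper) and the late addition of palladium should secure. It also needs a single ionisable allylic ester, secured by keeping the C13 oxygen as a silyl ether, and the product lactone, a poorer leaving group, should not re-ionise at 25–40 °C.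

Step 14
Reactants: 21 (1S,2S,3E,7E,11E,13R)-13-[(tert-butyldimethylsilyl)oxy]cembra-3,7,11,15(17)-tetraen-16,2-olide
Product: 22 (1S,2S,3E,7E,11E,13R)-13-hydroxycembra-3,7,11,15(17)-tetraen-16,2-olide
Conditions: HF·pyridine, pyridine, THF, 0 °C → rt
Reagents that add atoms: none
Why: buffered fluoride desilylation removes the secondary TBS ether without conjugate addition to the α-methylene lactone or ionisation of the allylic C–O bonds.

Step 15
Reactants: 22 (1S,2S,3E,7E,11E,13R)-13-hydroxycembra-3,7,11,15(17)-tetraen-16,2-olide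
Product: 23 (1S,2S,3E,7E,11E,13R)-13-acetoxycembra-3,7,11,15(17)-tetraen-16,2-olide (CNP0182196.1)
Conditions: Ac2O, pyridine, DMAP (cat.), CH2Cl2, 0 °C
Reagents that add atoms: acetic anhydride, CC(=O)OC(C)=O
Why: O-acetylation of the secondary allylic alcohol proceeds with retention at C13 and gives the target.

**Compound list**

1 | (2E,6E)-farnesol | CC(C)=CCC/C(C)=C/CC/C(C)=C/CO | starting material
2 | (2E,6E)-farnesyl acetate | CC(C)=CCC/C(C)=C/CC/C(C)=C/COC(C)=O | intermediate
3 | (2E,6E,10E)-12-hydroxy-3,7,11-trimethyldodeca-2,6,10-trien-1-yl acetate | OC/C(C)=C/CC/C(C)=C/CC/C(C)=C/COC(C)=O | intermediate (not isolated)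
4 | (2E,6E,10E)-3,7,11-trimethyl-12-oxododeca-2,6,10-trien-1-yl acetate | O=C/C(C)=C/CC/C(C)=C/CC/C(C)=C/COC(C)=O | intermediate
5 | 4-(trimethylsilyl)but-3-yn-2-one | CC(=O)C#C[Si](C)(C)C | starting material
6 | trimethyl{[4-(trimethylsilyl)but-1-en-3-yn-2-yl]oxy}silane | C=C(O[Si](C)(C)C)C#C[Si](C)(C)C | intermediate
7 | 12-O-trichlorosilyl ether of 8 | C[Si](C)(C)C#CC(=O)C[C@@H](O[Si](Cl)(Cl)Cl)/C(C)=C/CC/C(C)=C/CC/C(C)=C/COC(C)=O | intermediate (not isolated)
8 | (2E,6E,10E,12R)-12-hydroxy-3,7,11-trimethyl-14-oxo-16-(trimethylsilyl)hexadeca-2,6,10-trien-15-yn-1-yl acetate | C[Si](C)(C)C#CC(=O)C[C@@H](O)/C(C)=C/CC/C(C)=C/CC/C(C)=C/COC(C)=O | intermediate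
9 | (2E,6E,10E,12R)-12-[(tert-butyldimethylsilyl)oxy]-3,7,11-trimethyl-14-oxo-16-(trimethylsilyl)hexadeca-2,6,10-trien-15-yn-1-yl acetate | C[Si](C)(C)C#CC(=O)C[C@@H](O[Si](C)(C)C(C)(C)C)/C(C)=C/CC/C(C)=C/CC/C(C)=C/COC(C)=O | intermediate
10 | (2E,6E,10E,12R,14R)-12-[(tert-butyldimethylsilyl)oxy]-14-hydroxy-3,7,11-trimethyl-16-(trimethylsilyl)hexadeca-2,6,10-trien-15-yn-1-yl acetate | C[Si](C)(C)C#C[C@H](O)C[C@@H](O[Si](C)(C)C(C)(C)C)/C(C)=C/CC/C(C)=C/CC/C(C)=C/COC(C)=O | intermediate
11 | (2E,6E,10E,12R,14R)-12-[(tert-butyldimethylsilyl)oxy]-3,7,11-trimethylhexadeca-2,6,10-trien-15-yne-1,14-diol | C#C[C@H](O)C[C@@H](O[Si](C)(C)C(C)(C)C)/C(C)=C/CC/C(C)=C/CC/C(C)=C/CO | intermediate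
12 | (2E,6E,10E,12R,14R)-12-[(tert-butyldimethylsilyl)oxy]-14-hydroxy-3,7,11-trimethylhexadeca-2,6,10-trien-15-ynal | C#C[C@H](O)C[C@@H](O[Si](C)(C)C(C)(C)C)/C(C)=C/CC/C(C)=C/CC/C(C)=C/C=O | intermediate
13 | (2E,6E,10E,12R,14R)-12-[(tert-butyldimethylsilyl)oxy]-3,7,11-trimethyl-1-oxohexadeca-2,6,10-trien-15-yn-14-yl methanesulfonate | C#C[C@H](OS(C)(=O)=O)C[C@@H](O[Si](C)(C)C(C)(C)C)/C(C)=C/CC/C(C)=C/CC/C(C)=C/C=O | intermediate
14 | allenylindium(III) iodide methanesulfonate I(MsO)In–CH=C=CH–CH2–CH(OTBS)–chain–CHO (allene axis aS = P; 12R) | CS(=O)(=O)O[In](I)C([H])=[C@@]=C([H])C[C@@H](O[Si](C)(C)C(C)(C)C)/C(C)=C/CC/C(C)=C/CC/C(C)=C/C=O | intermediate (not isolated)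
15 | (1S,2R,3E,7E,11E,13R)-13-[(tert-butyldimethylsilyl)oxy]-1-ethynyl-4,8,12-trimethylcyclotetradeca-3,7,11-trien-2-ol | C#C[C@H]1[C@H](O)/C=C(\C)CC/C=C(\C)CC/C=C(\C)[C@H](O[Si](C)(C)C(C)(C)C)C1 | intermediate
16 | diisobutylaluminium alkoxide of the 1-(diisobutylaluminio)ethenyl analogue of 15 | C=C([Al](CC(C)C)CC(C)C)[C@H]1[C@H](O[Al](CC(C)C)CC(C)C)/C=C(\C)CC/C=C(\C)CC/C=C(\C)[C@H](O[Si](C)(C)C(C)(C)C)C1 | intermediate (not isolated)
17 | (1S,2S,3E,7E,11E,13R)-13-[(tert-butyldimethylsilyl)oxy]-4,8,12-trimethyl-1-[1-(4,4,5,5-tetramethyl-1,3,2-dioxaborolan-2-yl)ethenyl]cyclotetradeca-3,7,11-trien-2-ol (C2 geometry as in 15) | C=C(B1OC(C)(C)C(C)(C)O1)[C@H]1[C@H](O)/C=C(\C)CC/C=C(\C)CC/C=C(\C)[C@H](O[Si](C)(C)C(C)(C)C)C1 | intermediate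
18 | (1S,2R,3E,7E,11E,13R)-13-[(tert-butyldimethylsilyl)oxy]-4,8,12-trimethyl-1-[1-(4,4,5,5-tetramethyl-1,3,2-dioxaborolan-2-yl)ethenyl]cyclotetradeca-3,7,11-trien-2-yl 4-nitrobenzoate (C2 inverted relative to 17) | C=C(B1OC(C)(C)C(C)(C)O1)[C@H]2[C@@H](OC(=O)c3ccc(cc3)[N+](=O)[O-])/C=C(\C)CC/C=C(\C)CC/C=C(\C)[C@H](O[Si](C)(C)C(C)(C)C)C2 | intermediate
19 | carbon dioxide | O=C=O | starting material
20 | caesium 2-[(1S,2S,3E,7E,11E,13R)-13-[(tert-butyldimethylsilyl)oxy]-4,8,12-trimethyl-2-(4-nitrobenzoyloxy)cyclotetradeca-3,7,11-trien-1-yl]prop-2-enoate | [Cs+].[O-]C(=O)C(=C)[C@H]1[C@@H](OC(=O)c2ccc(cc2)[N+](=O)[O-])/C=C(\C)CC/C=C(\C)CC/C=C(\C)[C@H](O[Si](C)(C)C(C)(C)C)C1 | intermediate (not isolated)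
21 | (1S,2S,3E,7E,11E,13R)-13-[(tert-butyldimethylsilyl)oxy]cembra-3,7,11,15(17)-tetraen-16,2-olide | C=C1C(=O)O[C@H]2/C=C(\C)CC/C=C(\C)CC/C=C(\C)[C@H](O[Si](C)(C)C(C)(C)C)C[C@@H]12 | intermediate
22 | (1S,2S,3E,7E,11E,13R)-13-hydroxycembra-3,7,11,15(17)-tetraen-16,2-olide | C=C1C(=O)O[C@H]2/C=C(\C)CC/C=C(\C)CC/C=C(\C)[C@H](O)C[C@@H]12 | intermediate
23 | (1S,2S,3E,7E,11E,13R)-13-acetoxycembra-3,7,11,15(17)-tetraen-16,2-olide (CNP0182196.1) | C=C1C(=O)O[C@H]2/C=C(\C)CC/C=C(\C)CC/C=C(\C)[C@H](OC(C)=O)C[C@@H]12 | target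

**Totals and risks**

Total steps: 15. Longest linear sequence: 14 (steps 1, 2 and 4–15 from farnesol; step 3 is a side branch).

Steps most likely to fail:

1. Step 13 (Proposed new method). What may go wrong: protodeboronation of the hindered alkenylcopper instead of CO2 insertion, acyl transfer from copper to the ester, or elimination to a diene and facial leakage at the π-allyl stage. Fallback with known chemistry, setting out from 18: methanolysis of the 4-nitrobenzoate (K2CO3, MeOH, 0 °C) should give the C2-inverted hydroxy boronate F1. Copper-catalysed carboxylation of its alkenylboronate with CO2 ([(IPr)CuCl], KOt-Bu 2.1 equiv, THF, 65 °C) and acidic work-up should give the hydroxy acid F2. F2 lactonises by ordinary acyl–oxygen closure with retention at C2 (PPTS, CH2Cl2 if needed), and the route is rejoined at 21.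

2. Step 10. What may go wrong: intermolecular addition giving oligomers, protonation or racemisation of the allenylindium, or erosion of the anti preference inside the forming ring. Fallback, setting out from 12: Appel bromination (CBr4, PPh3, 2,6-lutidine, CH2Cl2, −20 °C) should give the propargylic bromide F3, and a Nozaki–Hiyama closure with CrCl2 (THF, high dilution) returns to the route at 15. This closure goes through radicals and a configurationally labile allenylchromium(III), so chirality is no longer transferred from the propargylic centre. C1 and C2 then rest on the anti preference of the cyclic transition state and on the C13 silyl ether, and 15 would have to be separated from its (1R,2S) diastereomer.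

3. Step 11. What may go wrong: loss of regiocontrol (aluminium on the terminal carbon), metallation of the alkyne C–H, or incomplete Al→B exchange. Fallback without the boron handle, setting out from 15: Mitsunobu inversion (4-nitrobenzoic acid, PPh3, DIAD, THF) should give the alkynyl 4-nitrobenzoate F4, and methanolysis (K2CO3, MeOH) the syn homopropargylic alcohol F5. Palladium-catalysed cyclocarbonylation of this alkynol (PdCl2, SnCl2, PPh3, CO, MeCN, 75 °C) builds the α-methylene lactone with retention at C2 and returns to the route at 21.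

Further compounds
F1 | step 13 | (1S,2R,3E,7E,11E,13R)-13-[(tert-butyldimethylsilyl)oxy]-4,8,12-trimethyl-1-[1-(4,4,5,5-tetramethyl-1,3,2-dioxaborolan-2-yl)ethenyl]cyclotetradeca-3,7,11-trien-2-ol (C2 epimer of 17) | C=C(B1OC(C)(C)C(C)(C)O1)[C@H]1[C@@H](O)/C=C(\C)CC/C=C(\C)CC/C=C(\C)[C@H](O[Si](C)(C)C(C)(C)C)C1
F2 | step 13 | 2-[(1S,2S,3E,7E,11E,13R)-13-[(tert-butyldimethylsilyl)oxy]-2-hydroxy-4,8,12-trimethylcyclotetradeca-3,7,11-trien-1-yl]prop-2-enoic acid | C=C(C(=O)O)[C@H]1[C@@H](O)/C=C(\C)CC/C=C(\C)CC/C=C(\C)[C@H](O[Si](C)(C)C(C)(C)C)C1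
F3 | step 10 | (2E,6E,10E,12R,14S)-14-bromo-12-[(tert-butyldimethylsilyl)oxy]-3,7,11-trimethylhexadeca-2,6,10-trien-15-ynal | C#C[C@@H](Br)C[C@@H](O[Si](C)(C)C(C)(C)C)/C(C)=C/CC/C(C)=C/CC/C(C)=C/C=O
F4 | step 11 | (1S,2S,3E,7E,11E,13R)-13-[(tert-butyldimethylsilyl)oxy]-1-ethynyl-4,8,12-trimethylcyclotetradeca-3,7,11-trien-2-yl 4-nitrobenzoate | C#C[C@H]1[C@@H](OC(=O)c2ccc(cc2)[N+](=O)[O-])/C=C(\C)CC/C=C(\C)CC/C=C(\C)[C@H](O[Si](C)(C)C(C)(C)C)C1
F5 | step 11 | (1S,2S,3E,7E,11E,13R)-13-[(tert-butyldimethylsilyl)oxy]-1-ethynyl-4,8,12-trimethylcyclotetradeca-3,7,11-trien-2-ol | C#C[C@H]1[C@@H](O)/C=C(\C)CC/C=C(\C)CC/C=C(\C)[C@H](O[Si](C)(C)C(C)(C)C)C1
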